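Everything rests on cutting the O1–C8a aryl ether of ring C. Ring A carries C6-OMe, C7-O and C8-OMe symmetrically about the C4a–C7 axis, the pattern of syringic acid, so C5 and C8a are equivalent and both can be brominated. The precursor is therefore a 2-methoxy-1,3-diketone joining a 4-benzyloxy-2,6-dibromo-3,5-dimethoxyphenyl ketone to the benzyl-protected ring B aroyl group. In one operation the enolate oxygen on the ring B side displaces either bromide under copper catalysis, closing the pyranone and leaving the other bromide at C5, peri to the C4 carbonyl, as the handle for the last oxygen before global debenzylation.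

Key step: step 6

Step 1
Reactants: 1 syringic acid
Product: 3 4-(benzyloxy)-3,5-dimethoxybenzoic acid, via benzyl 4-(benzyloxy)-3,5-dimethoxybenzoate 2 (not isolated)
Conditions: BnBr, K2CO3, DMF, 60 °C; then NaOH, MeOH/H2O, 70 °C; HCl
Reagents that add atoms: benzyl bromide, BrCc1ccccc1; sodium hydroxide, [Na+].[OH-]
Why: Williamson benzylation of phenoxide and carboxylate (SN2) followed by saponification of the unhindered benzyl ester, which leaves the aryl benzyl ether untouched.

Step 2
Reactants: 3 4-(benzyloxy)-3,5-dimethoxybenzoic acid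
Product: 4 4-(benzyloxy)-2,6-dibromo-3,5-dimethoxybenzoic acid
Conditions: Br2 (2.2 equiv), NaOAc, AcOH, rt → 50 °C, dark
Reagents that add atoms: bromine, BrBr
Why: Electrophilic aromatic bromination: each free ring carbon lies ortho to one methoxy group and para to the other, so both should be substituted, while the acetate buffer scavenges HBr and protects the benzyl ether.

Step 3
Reactants: 5 3,5-dihydroxy-4-methoxybenzoic acid
Product: 7 methyl 3,5-bis(benzyloxy)-4-methoxybenzoate, via methyl 3,5-dihydroxy-4-methoxybenzoate 6 (not isolated)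
Conditions: MeOH, cat. H2SO4, reflux; concentrate; then BnBr, K2CO3, DMF, 60 °C
Reagents that add atoms: methanol, CO; benzyl bromide, BrCc1ccccc1
Why: Fischer esterification followed by Williamson benzylation of both phenols; the methyl ester is stable to anhydrous K2CO3.

Step 4
Reactants: 7 methyl 3,5-bis(benzyloxy)-4-methoxybenzoate; 8 methyl methoxyacetate
Product: 10 1-[3,5-bis(benzyloxy)-4-methoxyphenyl]-2-methoxyethan-1-one, via methyl 3-[3,5-bis(benzyloxy)-4-methoxyphenyl]-2-methoxy-3-oxopropanoate 9 (not isolated)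
Conditions: NaH, THF, reflux (8 added slowly); AcOH; concentrate; then LiCl, H2O, DMSO, 120 °C
Reagents that add atoms: none
Why: Crossed Claisen condensation of the enolate of 8 with the non-enolisable aryl ester, driven by deprotonation of the beta-keto ester, then Krapcho dealkoxycarbonylation under neutral conditions that spare the benzyl ethers.

Step 5
Reactants: 4 4-(benzyloxy)-2,6-dibromo-3,5-dimethoxybenzoic acid; 10 1-[3,5-bis(benzyloxy)-4-methoxyphenyl]-2-methoxyethan-1-one
Product: 12 1-[4-(benzyloxy)-2,6-dibromo-3,5-dimethoxyphenyl]-3-[3,5-bis(benzyloxy)-4-methoxyphenyl]-2-methoxypropane-1,3-dione, via 4-(benzyloxy)-2,6-dibromo-3,5-dimethoxybenzoyl chloride 11 (not isolated)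
Conditions: 4, (COCl)2, cat. DMF, CH2Cl2, 0 °C → rt, concentrate; then 10, MgBr2·OEt2, i-Pr2NEt, CH2Cl2, 0 °C → rt; aq. HCl
Reagents that add atoms: none
Why: Vilsmeier-type conversion of the acid to the acyl chloride, then soft enolisation of the alpha-methoxy ketone to a chelated magnesium enolate that is acylated on carbon (Claisen-type C-acylation); the diketone stays bound as its magnesium chelate, which should block a second acylation.

Step 6
Reactants: 12 1-[4-(benzyloxy)-2,6-dibromo-3,5-dimethoxyphenyl]-3-[3,5-bis(benzyloxy)-4-methoxyphenyl]-2-methoxypropane-1,3-dione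
Product: 13 7-(benzyloxy)-2-[3,5-bis(benzyloxy)-4-methoxyphenyl]-5-bromo-3,6,8-trimethoxy-4H-chromen-4-one
Conditions: CuBr (10 mol %), K2CO3, dry degassed DMF, 90 °C, argon
Reagents that add atoms: none
Why: K2CO3 removes the proton of the central CH(OMe), and the enolate oxygen on the ring B carbonyl carbon binds monovalent copper, which inserts into an adjacent C–Br bond and forms O1–C8a by reductive elimination; direct addition–elimination at this carbonyl-activated carbon leads to the same bond. The closest known reaction type is the intramolecular Ullmann-type O-arylation of 1-(2-haloaryl)-1,3-diketones to chromones and flavones. Ring C closes as a six-membered pyranone through oxygen onto the arene carbon ortho to the ketone, whereas closure through the C4 oxygen or through C3 would need a four-membered ring. No stereocentre is formed. The step needs exactly one bromide to react: the two are related by the symmetry of ring A, so either closure gives the same flavone, and once the single enolate oxygen is spent nothing can reach the second bromide, which ends at C5.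

Step 7
Reactants: 13 7-(benzyloxy)-2-[3,5-bis(benzyloxy)-4-methoxyphenyl]-5-bromo-3,6,8-trimethoxy-4H-chromen-4-one
Product: 14 5,7-bis(benzyloxy)-2-[3,5-bis(benzyloxy)-4-methoxyphenyl]-3,6,8-trimethoxy-4H-chromen-4-one
Conditions: CuI (10 mol %), 3,4,7,8-tetramethyl-1,10-phenanthroline (20 mol %), Cs2CO3, BnOH, toluene, 110 °C
Reagents that add atoms: benzyl alcohol, OCc1ccccc1
Why: Ullmann-type copper-catalysed C–O coupling of the aryl bromide with a primary alcohol, helped by the peri C4 carbonyl oxygen that can hold copper next to C5–Br; carbonate and an alcohol are used in place of hydroxide because hot hydroxide opens 3-methoxyflavones to diketones that fragment by retro-Claisen cleavage.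

Step 8
Reactants: 14 5,7-bis(benzyloxy)-2-[3,5-bis(benzyloxy)-4-methoxyphenyl]-3,6,8-trimethoxy-4H-chromen-4-one
Product: 15 5,7-dihydroxy-2-(3,5-dihydroxy-4-methoxyphenyl)-3,6,8-trimethoxy-4H-chromen-4-one (5,7,3',5'-tetrahydroxy-3,6,8,4'-tetramethoxyflavone)
Conditions: H2 (1 atm), 10% Pd/C, EtOAc/MeOH, rt
Reagents that add atoms: none
Why: Catalytic hydrogenolysis of the four benzyl ethers over palladium; the tetrasubstituted, carbonyl-conjugated C2=C3 bond and the aryl methyl ethers should not be touched at 1 atm.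

Compound list
1 | syringic acid (4-hydroxy-3,5-dimethoxybenzoic acid) | COc1cc(C(=O)O)cc(OC)c1O | starting material
2 | benzyl 4-(benzyloxy)-3,5-dimethoxybenzoate | COc1cc(C(=O)OCc2ccccc2)cc(OC)c1OCc1ccccc1 | intermediate
3 | 4-(benzyloxy)-3,5-dimethoxybenzoic acid | COc1cc(C(=O)O)cc(OC)c1OCc1ccccc1 | intermediate
4 | 4-(benzyloxy)-2,6-dibromo-3,5-dimethoxybenzoic acid | COc1c(Br)c(C(=O)O)c(Br)c(OC)c1OCc1ccccc1 | intermediate
5 | 3,5-dihydroxy-4-methoxybenzoic acid | COc1c(O)cc(C(=O)O)cc1O | starting material
6 | methyl 3,5-dihydroxy-4-methoxybenzoate | COC(=O)c1cc(O)c(OC)c(O)c1 | intermediate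
7 | methyl 3,5-bis(benzyloxy)-4-methoxybenzoate | COC(=O)c1cc(OCc2ccccc2)c(OC)c(OCc2ccccc2)c1 | intermediate
8 | methyl methoxyacetate | COCC(=O)OC | starting material
9 | methyl 3-[3,5-bis(benzyloxy)-4-methoxyphenyl]-2-methoxy-3-oxopropanoate (racemic, enolisable) | COC(=O)C(OC)C(=O)c1cc(OCc2ccccc2)c(OC)c(OCc2ccccc2)c1 | intermediate
10 | 1-[3,5-bis(benzyloxy)-4-methoxyphenyl]-2-methoxyethan-1-one | COCC(=O)c1cc(OCc2ccccc2)c(OC)c(OCc2ccccc2)c1 | intermediate
11 | 4-(benzyloxy)-2,6-dibromo-3,5-dimethoxybenzoyl chloride | COc1c(Br)c(C(=O)Cl)c(Br)c(OC)c1OCc1ccccc1 | intermediate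
12 | 1-[4-(benzyloxy)-2,6-dibromo-3,5-dimethoxyphenyl]-3-[3,5-bis(benzyloxy)-4-methoxyphenyl]-2-methoxypropane-1,3-dione, drawn as its chelated enol | COc1c(Br)c(C(=O)/C(OC)=C(\O)c2cc(OCc3ccccc3)c(OC)c(OCc3ccccc3)c2)c(Br)c(OC)c1OCc1ccccc1 | intermediate
13 | 7-(benzyloxy)-2-[3,5-bis(benzyloxy)-4-methoxyphenyl]-5-bromo-3,6,8-trimethoxy-4H-chromen-4-one | COc1c(Br)c2c(=O)c(OC)c(-c3cc(OCc4ccccc4)c(OC)c(OCc4ccccc4)c3)oc2c(OC)c1OCc1ccccc1 | intermediate
14 | 5,7-bis(benzyloxy)-2-[3,5-bis(benzyloxy)-4-methoxyphenyl]-3,6,8-trimethoxy-4H-chromen-4-one | COc1c(OCc2ccccc2)c2c(=O)c(OC)c(-c3cc(OCc4ccccc4)c(OC)c(OCc4ccccc4)c3)oc2c(OC)c1OCc1ccccc1 | intermediate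
15 | 5,7-dihydroxy-2-(3,5-dihydroxy-4-methoxyphenyl)-3,6,8-trimethoxy-4H-chromen-4-one | COc1c(O)cc(-c2oc3c(OC)c(O)c(OC)c(O)c3c(=O)c2OC)cc1O | target

Total step count: 8. Longest linear sequence: 6 steps (steps 1, 2, 5, 6, 7, 8 from syringic acid; equally steps 3, 4, 5, 6, 7, 8 from 3,5-dihydroxy-4-methoxybenzoic acid).

Steps most likely to fail

Step 6. The diketone may fragment by retro-Claisen cleavage under base before it closes, or closure may be slow because the aroyl group must turn into the plane of ring A against the second bromine. The fallback sets out from 12 and forms O1–C8a intermolecularly, closing ring C afterwards by condensation at C2. Copper-catalysed etherification of both bromides (CuI, 3,4,7,8-tetramethyl-1,10-phenanthroline, Cs2CO3, excess BnOH, toluene, 110 °C) should give 1-[2,4,6-tris(benzyloxy)-3,5-dimethoxyphenyl]-3-[3,5-bis(benzyloxy)-4-methoxyphenyl]-2-methoxypropane-1,3-dione F1. Hydrogenolysis (H2, 10% Pd/C, EtOAc/MeOH) should then free 1-(2,4,6-trihydroxy-3,5-dimethoxyphenyl)-3-(3,5-dihydroxy-4-methoxyphenyl)-2-methoxypropane-1,3-dione F2. Acid-catalysed cyclodehydration of this o-hydroxyaryl diketone (AcOH, cat. H2SO4, 60 °C) comes back to the route at 15; the two ortho hydroxyls are equivalent, so only one flavone can form. Any material that closes to 14 under the etherification conditions simply goes on to step 8.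

Step 5. Attack at the acyl carbon of 11 is shielded by two ortho bromines, so the coupling may stall or drift to O-acylation of the enolate. The fallback sets out from 11 and replaces the acyl substitution by an aldol addition and an oxidation. Reduction with LiAlH(OtBu)3 (THF, −78 °C) should give 4-(benzyloxy)-2,6-dibromo-3,5-dimethoxybenzaldehyde F3. The lithium enolate of 10 (LDA, THF, −78 °C) should add to it to give 3-[4-(benzyloxy)-2,6-dibromo-3,5-dimethoxyphenyl]-1-[3,5-bis(benzyloxy)-4-methoxyphenyl]-3-hydroxy-2-methoxypropan-1-one F4 as a mixture of diastereomers, both stereocentres being erased next. Oxidation with Dess–Martin periodinane (CH2Cl2, rt) comes back to the route at 12.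

Step 7. Bromine may be lost reductively at C5 through hydride transfer from a copper benzyloxide, or coupling may be sluggish at a carbon flanked on both sides. The fallback sets out from 13 and uses a hydroxide surrogate under palladium catalysis, with no alkoxide hydride donor and no free hydroxide. Coupling with (E)-benzaldoxime (Pd2(dba)3, tBuBrettPhos, Cs2CO3, DMF, 80 °C) should give the O-aryl oxime 5-[(E)-(benzylideneamino)oxy]-7-(benzyloxy)-2-[3,5-bis(benzyloxy)-4-methoxyphenyl]-3,6,8-trimethoxy-4H-chromen-4-one F5. This fragments in the same flask to benzonitrile and 7-(benzyloxy)-2-[3,5-bis(benzyloxy)-4-methoxyphenyl]-5-hydroxy-3,6,8-trimethoxy-4H-chromen-4-one F6. Hydrogenolysis as in step 8 comes back to the route at 15. Should the pyranone open and reclose at any point under base, the symmetric ring A regenerates the same flavone.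

Further compounds
F1 | step 6 | 1-[2,4,6-tris(benzyloxy)-3,5-dimethoxyphenyl]-3-[3,5-bis(benzyloxy)-4-methoxyphenyl]-2-methoxypropane-1,3-dione | COc1c(OCc2ccccc2)c(C(=O)C(OC)C(=O)c2cc(OCc3ccccc3)c(OC)c(OCc3ccccc3)c2)c(OCc2ccccc2)c(OC)c1OCc1ccccc1
F2 | step 6 | 1-(2,4,6-trihydroxy-3,5-dimethoxyphenyl)-3-(3,5-dihydroxy-4-methoxyphenyl)-2-methoxypropane-1,3-dione | COc1c(O)c(C(=O)C(OC)C(=O)c2cc(O)c(OC)c(O)c2)c(O)c(OC)c1O
F3 | step 5 | 4-(benzyloxy)-2,6-dibromo-3,5-dimethoxybenzaldehyde | COc1c(Br)c(C=O)c(Br)c(OC)c1OCc1ccccc1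
F4 | step 5 | 3-[4-(benzyloxy)-2,6-dibromo-3,5-dimethoxyphenyl]-1-[3,5-bis(benzyloxy)-4-methoxyphenyl]-3-hydroxy-2-methoxypropan-1-one (mixture of diastereomers) | COc1c(Br)c(C(O)C(OC)C(=O)c2cc(OCc3ccccc3)c(OC)c(OCc3ccccc3)c2)c(Br)c(OC)c1OCc1ccccc1
F5 | step 7 | 5-[(E)-(benzylideneamino)oxy]-7-(benzyloxy)-2-[3,5-bis(benzyloxy)-4-methoxyphenyl]-3,6,8-trimethoxy-4H-chromen-4-one | COc1c(O/N=C/c2ccccc2)c2c(=O)c(OC)c(-c3cc(OCc4ccccc4)c(OC)c(OCc4ccccc4)c3)oc2c(OC)c1OCc1ccccc1
F6 | step 7 | 7-(benzyloxy)-2-[3,5-bis(benzyloxy)-4-methoxyphenyl]-5-hydroxy-3,6,8-trimethoxy-4H-chromen-4-one | COc1c(O)c2c(=O)c(OC)c(-c3cc(OCc4ccccc4)c(OC)c(OCc4ccccc4)c3)oc2c(OC)c1OCc1ccccc1
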